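## Retrosynthetic overview

- The target depside is cut at the ring B aryl–C(=O) bond, not at the ester C–O bond. The partners are an electrophilic aryl iodide and an aryl formate that serves as an aryloxycarbonyl anion (acyl anion) equivalent, joined by palladium.
- Ring B partner: 2,5-dimethylresorcinol 1 → monochloride 2 → chloro-iodide 3, by two electrophilic halogenations.
- Ring A partner: methyl orsellinate 4 → 4-O-formate 5. Then 3 + 5 → (CO 6 and phenoxide 7, formed in the flask) → target 8.
- No ring is built: both benzene rings are bought intact. No protecting groups are used.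

Assumption: the target has no stereocentre and is achiral, so "single enantiomer" is taken to mean the compound exactly as drawn.

## Route

Step 1
Reactants: 1 2,5-dimethylbenzene-1,3-diol (2,5-dimethylresorcinol)
Product: 2 4-chloro-2,5-dimethylbenzene-1,3-diol
Conditions: SO2Cl2 (1.0 equiv, slow addition), Et2O, 0 °C to rt
Reagents that add atoms: sulfuryl chloride, O=S(=O)(Cl)Cl
Why: Electrophilic aromatic chlorination; the two free ring positions of symmetric 1 are equivalent (each ortho to one OH and para to the other), so one equivalent of SO2Cl2 in ether gives a single monochloride, and the new chlorine slows a second substitution.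

Step 2
Reactants: 2 4-chloro-2,5-dimethylbenzene-1,3-diol
Product: 3 4-chloro-6-iodo-2,5-dimethylbenzene-1,3-diol
Conditions: NIS (1.05 equiv), MeCN, 0 °C, dark; aq. Na2S2O3 work-up
Reagents that add atoms: N-iodosuccinimide, O=C1CCC(=O)N1I
Why: Electrophilic aromatic iodination at the only remaining ring C–H, which is ortho to one hydroxyl and para to the other, so no regiochemical choice exists.

Step 3
Reactants: 4 methyl 2,4-dihydroxy-6-methylbenzoate (methyl orsellinate)
Product: 5 methyl 4-(formyloxy)-2-hydroxy-6-methylbenzoate
Conditions: HCO2H/Ac2O (60 °C, 1 h), then 4, NaOAc (0.2 equiv), 0 °C to rt; strip volatiles with toluene, short dry silica plug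
Reagents that add atoms: acetic formic anhydride, CC(=O)OC=O (made in the flask from formic acid, O=CO, and acetic anhydride, CC(=O)OC(C)=O)
Why: O-formylation of a phenol with a mixed anhydride; the formyl carbonyl is the more electrophilic end of the anhydride, and the 4-OH reacts ahead of the 2-OH, which is hydrogen-bonded to the ester carbonyl and more hindered.

Step 4
Reactants: 3 4-chloro-6-iodo-2,5-dimethylbenzene-1,3-diol; 5 methyl 4-(formyloxy)-2-hydroxy-6-methylbenzoate (2.0 equiv)
Product: 8 methyl 4-[(3-chloro-4,6-dihydroxy-2,5-dimethylbenzoyl)oxy]-2-hydroxy-6-methylbenzoate, via carbon monoxide 6 (not isolated), via triethylammonium aryloxide 7 (not isolated)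
Conditions: Pd(OAc)2 (5 mol %), Xantphos (7.5 mol %), NEt3 (3 equiv), degassed dry MeCN, sealed tube, 80 °C
Reagents that add atoms: none
Why: Palladium-catalysed aryloxycarbonylation of an aryl iodide with an aryl formate: 5 delivers its normally electrophilic formate carbon as an aryloxycarbonyl anion equivalent (NEt3 releases it as CO 6 plus phenoxide 7), and oxidative addition of the C–I bond of 3 to zerovalent palladium (C–Cl untouched), CO insertion and C–O reductive elimination join it to the electrophilic iodide carbon, while the unhindered, more acidic 4-oxygen of ring A outcompetes the doubly flanked phenols of ring B and the chelated 2-OH.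

## Compound list

1 | 2,5-dimethylbenzene-1,3-diol (2,5-dimethylresorcinol) | Cc1cc(O)c(C)c(O)c1 | starting material
2 | 4-chloro-2,5-dimethylbenzene-1,3-diol | Cc1cc(O)c(C)c(O)c1Cl | intermediate
3 | 4-chloro-6-iodo-2,5-dimethylbenzene-1,3-diol | Cc1c(Cl)c(O)c(C)c(O)c1I | intermediate
4 | methyl 2,4-dihydroxy-6-methylbenzoate (methyl orsellinate) | COC(=O)c1c(C)cc(O)cc1O | starting material
5 | methyl 4-(formyloxy)-2-hydroxy-6-methylbenzoate | COC(=O)c1c(C)cc(OC=O)cc1O | intermediate
6 | carbon monoxide | [C-]#[O+] | intermediate
7 | triethylammonium 3-hydroxy-4-(methoxycarbonyl)-5-methylphenolate | CC[NH+](CC)CC.COC(=O)c1c(C)cc([O-])cc1O | intermediate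
8 | methyl 4-[(3-chloro-4,6-dihydroxy-2,5-dimethylbenzoyl)oxy]-2-hydroxy-6-methylbenzoate | COC(=O)c1c(C)cc(OC(=O)c2c(C)c(Cl)c(O)c(C)c2O)cc1O | target

## Step count and risks

Total steps: 4. Longest linear sequence: 3 (1 → 2 → 3 → 8); the second branch is 4 → 5 → 8.

**Step 4 (highest risk).** The free phenols of ring B may capture the acyl–palladium stage and give oligoesters, or 3 may simply lose iodine. The fallback sets out from 3 and masks the phenols before the coupling. Both hydroxyls are capped with MOMCl/i-Pr2NEt in CH2Cl2 to give 1-chloro-5-iodo-2,4-bis(methoxymethoxy)-3,6-dimethylbenzene F1. F1 is coupled with 5 under the step 4 conditions (again through 6 and 7) to give methyl 4-{[3-chloro-4,6-bis(methoxymethoxy)-2,5-dimethylbenzoyl]oxy}-2-hydroxy-6-methylbenzoate F2. Both acetals are then removed with TFA/CH2Cl2/H2O at 0 °C to rt, which the hindered aryl ester tolerates, and the route comes back at 8.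

**Step 1.** Over-chlorination to the 4,6-dichloride, or a mono/di mixture that is hard to separate, would spoil the sequence. The fallback sets out from 1 and moves the chlorination to the end. Compound 1 is mono-iodinated with NIS (1.0 equiv, MeCN, −20 °C) to 4-iodo-2,5-dimethylbenzene-1,3-diol F3; mono- and di-iodide should separate readily on silica. F3 is coupled with 5 under the step 4 conditions to give methyl 4-[(2,4-dihydroxy-3,6-dimethylbenzoyl)oxy]-2-hydroxy-6-methylbenzoate F4. F4 is chlorinated with NCS (1.0 equiv, MeCN, 0 °C) at the one free position of ring B, which is ortho and para to two free hydroxyls and should react ahead of ring A, whose single free OH is chelated. The route comes back at 8.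

**Step 3.** The formate 5 is moisture-sensitive and may hydrolyse on isolation or be contaminated with acetate or bis-formate. The fallback sets out from 4 and drops the preformed formate. Compounds 3 and 4 (2 equiv) are joined in a three-component aryloxycarbonylation under a CO balloon (1 atm) with the same Pd(OAc)2/Xantphos/NEt3 system in MeCN at 80 °C, and the route comes back at 8. This fallback makes no new compound (F0).

## Further compounds

F1 | step 4 | 1-chloro-5-iodo-2,4-bis(methoxymethoxy)-3,6-dimethylbenzene | COCOc1c(C)c(OCOC)c(Cl)c(C)c1I
F2 | step 4 | methyl 4-{[3-chloro-4,6-bis(methoxymethoxy)-2,5-dimethylbenzoyl]oxy}-2-hydroxy-6-methylbenzoate | COC(=O)c1c(C)cc(OC(=O)c2c(C)c(Cl)c(OCOC)c(C)c2OCOC)cc1O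
F3 | step 1 | 4-iodo-2,5-dimethylbenzene-1,3-diol | Cc1cc(O)c(C)c(O)c1I
F4 | step 1 | methyl 4-[(2,4-dihydroxy-3,6-dimethylbenzoyl)oxy]-2-hydroxy-6-methylbenzoate | COC(=O)c1c(C)cc(OC(=O)c2c(C)cc(O)c(C)c2O)cc1O
F0 | step 3 | none | none
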